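Ring A (C1–C6) is read as a reduced 1,4-benzoquinone. C6 (tertiary carbinol) and C3 (alkylidene) are the former carbonyls. Spiro C1 holds the ester carbon that becomes C10. The cis pair, C7 on C1 and chain C1'–C3' on C2, is one four-carbon diene. A single catalytic asymmetric endo Diels–Alder reaction joins 2-methoxycarbonyl-1,4-benzoquinone (from methyl gentisate) and bought (E)-1-acetoxybutadiene. It forms C1–C7 and C2–C1', fixes C1 and C2, and closes a sacrificial cyclohexene. That ring is later cut between C7 and C3', and ring B is then closed onto C7 by a carbonyl-ene reaction.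

Key step: step 2

Atom labels (used for all compounds):
- Ring A: C1 (spiro), C2 (CH bearing chain C1'–C3'), C3 (alkylidene carbon), C4, C5, C6 (C(OH)CH3).
- Ring B: C1, C7 (CHOH), C8 (CH bearing the side chain), C9, C10.
- Side chain: C11 (bears C12H2OAc)=C13–C14=C15–C16(=CH2)–homoprenyl.
- Ring S: the sacrificial ring C1–C7–C3'–C2'–C1'–C2.

The pybox ligand has to shield the quinone face that would lead to the antipode of 4; the two ligand enantiomers are equally available, and one calibration run settles the choice.

Step 1
Reactants: 1 methyl 2,5-dihydroxybenzoate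
Product: 2 2-methoxycarbonyl-1,4-benzoquinone
Conditions: Ag2O (2.5 equiv), MgSO4, CH2Cl2, rt, dark; filtered and used at once
Reagents that add atoms: none
Why: Two-electron oxidation of a hydroquinone by Ag2O is the standard mild entry to ester-activated benzoquinones, and the dry medium avoids hydration of the electrophilic product.

Step 2
Reactants: 2 2-methoxycarbonyl-1,4-benzoquinone; 3 (E)-1-acetoxybuta-1,3-diene
Product: 4 endo adduct, a cis-fused bicycle of the ring A enedione (C6=O, C4=C5, C3=O) and cyclohexene ring S (C2'=C3'); C10 ester on C1 and H on C2 lie on the same face, and the 7-OAc is trans to the ester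
Conditions: Gd(OTf)3 (10 mol %), chiral 2,6-bis(4-phenyl-4,5-dihydro-1,3-oxazol-2-yl)pyridine (12 mol %, the enantiomer that furnishes 4), 4 Å MS, CH2Cl2, −78 °C; 3 as 2.5 equiv of the commercial E/Z mixture (only the E isomer reacts)
Reagents that add atoms: none
Why: The chiral Lewis acid binds the quinone as a chelate through the ester carbonyl and the C6 carbonyl and lowers the LUMO of the C1=C2 bond only, so the diene adds in a concerted, asynchronous, normal-demand [4+2] cycloaddition, a reaction type known for 2-alkoxycarbonylquinones and 1-oxygenated butadienes under chiral Lewis acid catalysis. Ring S closes by suprafacial–suprafacial cycloaddition, both σ bonds (C1–C7 and C2–C1') forming in one step. C1 and C2 come out cis because the addition is suprafacial on the ring double bond, and their absolute configuration is set by the ligand, which covers one face of the chelated quinone. C7 is set by the endo rule together with the E geometry of the diene, which places the acetoxy group on the side of the C6 carbonyl branch and trans to the ester. Site selectivity comes from the ester, which makes C1=C2 the more electron-poor double bond. Regioselectivity comes from the largest LUMO coefficient at unsubstituted C2 (conjugate position of both the ester and the C6 ketone), which pairs with the largest HOMO coefficient at the CH2 terminus of the dienyl acetate.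

Step 3
Reactants: 4 endo adduct
Product: 5 saturated cis-fused 3,6-dione (C4=C5 and C2'=C3' hydrogenated; the three stereocentres unchanged)
Conditions: H2 (1 atm), 5% Rh/Al2O3, EtOAc, rt
Reagents that add atoms: none
Why: Heterogeneous catalytic hydrogenation saturates the enedione and the cis-disubstituted alkene in one operation, Rh on alumina being little prone to hydrogenolysis of the allylic acetate, and no stereocentre is made or touched.

Step 4
Reactants: 5 saturated dione
Product: 6 C3 ethylene ketal of 5 (C6 ketone free)
Conditions: (Me3SiOCH2)2 (1.2 equiv), Me3SiOTf (5 mol %), CH2Cl2, −78 to −30 °C; pyridine quench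
Reagents that add atoms: 1,2-bis(trimethylsilyloxy)ethane, C[Si](C)(C)OCCO[Si](C)(C)C
Why: Aprotic Noyori-type ketalisation is sterically controlled, so only the C3 carbonyl next to a CH reacts while the C6 carbonyl next to quaternary C1 stays free, and the cold non-protic medium avoids enolisation and epimerisation at C2.

Step 5
Reactants: 6 keto ketal
Product: 7 tertiary alcohol with CH3 and OH on C6, CH3 cis to the C10 ester and OH cis to C7
Conditions: MeLi and CeCl3 (1.5 equiv each, premixed), THF, −78 °C; cold aqueous quench
Reagents that add atoms: methyllithium, [Li]C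
Why: Organocerium 1,2-addition is fast on hindered enolisable ketones and slow on esters at −78 °C, and the nucleophile enters on the convex face of the cis-fused bicycle (the face of the C10 ester and H-2, away from ring S), which sets C6.

Step 6
Reactants: 7 tertiary alcohol
Product: 8 C6 triethylsilyl ether of 7
Conditions: Et3SiOTf, 2,6-lutidine, CH2Cl2, 0 °C to rt
Reagents that add atoms: triethylsilyl triflate, CC[Si](CC)(CC)OS(=O)(=O)C(F)(F)F
Why: Silyl triflate silylation of the hindered tertiary alcohol blocks retro-aldol cleavage of the C1–C6 bond in the carbonyl compounds that follow and later serves as a bulky non-chelating group.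

Step 7
Reactants: 8 silyl ether
Product: 9 diol with C10H2OH on C1 and free 7-OH (C6-OSiEt3 and C3 ketal kept)
Conditions: i-Bu2AlH (6 equiv), CH2Cl2, −78 to 0 °C; aqueous work-up
Reagents that add atoms: none
Why: Hydride reduction converts the angular ester into the C10 carbinol and cleaves the acetate in the same operation, and the weakly nucleophilic aluminium alkoxides are unlikely to trigger silyl migration.

Step 8
Reactants: 9 diol
Product: 10 keto aldehyde (C10HO on C1, C7 ketone)
Conditions: Dess–Martin periodinane (3 equiv), CH2Cl2, 0 °C to rt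
Reagents that add atoms: none
Why: Dess–Martin oxidation under neutral conditions takes the primary and the secondary alcohol to aldehyde and ketone at once without opening the non-enolisable 1,3-dicarbonyl unit at C1.

Step 9
Reactants: 10 keto aldehyde
Product: 11 vinyl ketone (C10H=C9H2 on C1, C7 ketone)
Conditions: Ph3PCH3Br, KN(SiMe3)2 (1.1 equiv each), THF, 0 °C; then 10, −78 to 0 °C
Reagents that add atoms: methyltriphenylphosphonium bromide, C[P+](c1ccccc1)(c1ccccc1)c1ccccc1.[Br-]
Why: Wittig methylenation distinguishes the aldehyde from the more hindered, enolisable C7 ketone, so about one equivalent of ylide installs C9 as a vinyl group on C1.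

Step 10
Reactants: 11 vinyl ketone
Product: 12 C7=C3' tert-butyldimethylsilyl enol ether of 11
Conditions: t-BuMe2SiOTf, Et3N, CH2Cl2, 0 °C
Reagents that add atoms: tert-butyldimethylsilyl triflate, CC(C)(C)[Si](C)(C)OS(=O)(=O)C(F)(F)F
Why: Soft enolisation with silyl triflate and amine can only go towards C3' because C1 is quaternary, so a single silyl enol ether marks the C7–C3' bond for cleavage.

Step 11
Reactants: 12 silyl enol ether
Product: 14 monocyclic diol carrying C7H2OH plus vinyl on C1 and 3-hydroxypropyl on C2 cis to C7, via aldehyde silyl ester 13 (not isolated)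
Conditions: O3, CH2Cl2, −78 °C (Sudan Red 7B end point); PPh3; then i-Bu2AlH (5 equiv), −78 to 0 °C; aqueous work-up
Reagents that add atoms: ozone, [O-][O+]=O
Why: Ozonolysis is chemoselective for the electron-rich silyl enol ether over the hindered monosubstituted vinyl group when stopped at the indicator end point, and the hydride stage reduces aldehyde and silyl ester to the two primary alcohols without touching C1, C2 or C6.

Step 12
Reactants: 14 diol
Product: 15 C3' tert-butyldiphenylsilyl ether of 14 (C7H2OH free)
Conditions: t-BuPh2SiCl (1.05 equiv), imidazole, CH2Cl2, 0 °C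
Reagents that add atoms: tert-butyldiphenylsilyl chloride, CC(C)(C)[Si](Cl)(c1ccccc1)c1ccccc1
Why: In this sterically controlled monosilylation the bulky chlorosilane reacts with the unhindered C3' alcohol and not with the neopentyl C7 alcohol.

Step 13
Reactants: 16 prop-2-yn-1-ol
Product: 18 (Z)-2-(iodomethylene)pent-4-en-1-ol, via alkenylmagnesium alkoxide 17 (not isolated)
Conditions: allylMgBr (3 equiv), CuI (10 mol %), Et2O, 0 °C to rt; then I2, −30 °C
Reagents that add atoms: allylmagnesium bromide, C=CC[Mg]Br; iodine, [I][I]
Why: Copper-catalysed carbomagnesiation of propargyl alcohol proceeds by anti addition through a five-membered magnesium alkoxide chelate, so iodinolysis gives the Z-iodoalkene with iodine cis to CH2OH.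

Step 14
Reactants: 18 iodo alcohol
Product: 19 tert-butyldimethylsilyl ether of 18 (Z)
Conditions: t-BuMe2SiCl, imidazole, CH2Cl2, rt
Reagents that add atoms: tert-butyldimethylsilyl chloride, CC(C)(C)[Si](C)(C)Cl
Why: Standard silylation of a primary allylic alcohol gives the C12 oxygen a group that is poorly coordinating and can later be removed selectively.

Step 15
Reactants: 15 vinyl alcohol; 19 iodoalkene
Product: 21 coupled product C1–C10H2–C9H2–C8H=C11(C12H2OSiMe2t-Bu)–C13H2–C14H=C15H2 with C9 cis to C12, via B-alkyl borane 20 (not isolated)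
Conditions: 9-BBN-H (2.5 equiv), THF, rt to 40 °C; H2O; then 19, PdCl2(dppf) (5 mol %), AsPh3, Cs2CO3, DMF/THF/H2O, rt
Reagents that add atoms: none
Why: Anti-Markovnikov hydroboration of the vinyl group followed by B-alkyl Suzuki–Miyaura coupling joins C9 to C8 with retention of the iodoalkene geometry, excess borane being destroyed with water before the diene-containing partner is added.

Step 16
Reactants: 21 ketal
Product: 22 C3 ketone (C7H2OH free, partly resting as its bridged hemiketal)
Conditions: pyridinium p-toluenesulfonate (0.2 equiv), acetone/H2O 10:1, 40 °C, short contact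
Reagents that add atoms: water, O
Why: Mild acid-catalysed ketal hydrolysis frees the sterically strained C3 ketal faster than it attacks the silyl ethers, and short exposure limits enolisation towards C2.

Step 17
Reactants: 22 keto alcohol
Product: 23 C7 triethylsilyl ether of 22
Conditions: Et3SiCl, imidazole, CH2Cl2, 0 °C
Reagents that add atoms: triethylsilyl chloride, CC[Si](Cl)(CC)CC
Why: Silylation drains the open primary alcohol from the hemiketal equilibrium and keeps the C7 oxygen, which sits 1,3-diaxial to C3, from reacting with that centre in the next two steps.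

Step 18
Reactants: 23 ketone
Product: 24 tertiary allylic alcohol (isopropenyl and OH on C3, OH cis to C7; this centre is lost in step 19)
Conditions: isopropenylMgBr (2 equiv), LaCl3·2LiCl (1 equiv), THF, −20 to 0 °C
Reagents that add atoms: isopropenylmagnesium bromide, C=C(C)[Mg]Br
Why: Lanthanide-assisted Grignard 1,2-addition suppresses enolisation, and attack from the equatorial side, anti to the axial C7H2OSiEt3 group, should give the axial alcohol.

Step 19
Reactants: 24 tertiary allylic alcohol
Product: 25 (E)-enal C3=C(CH3)CHO with CHO cis to C4 and CH3 cis to C2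
Conditions: pyridinium chlorochromate [C5H5NH][CrO3Cl] (4 equiv), 4 Å MS, CH2Cl2, rt
Reagents that add atoms: pyridinium chlorochromate (supplies the aldehyde oxygen), [O-][Cr](=O)(=O)Cl.c1cc[nH+]cc1
Why: In the Babler–Dauben oxidative transposition the tertiary chromate ester undergoes a [3,3] shift and the primary chromate is oxidised, and the chromium-bearing CH2 terminus should turn to the unbranched C4 side, away from the substituted C2, which sets the alkene geometry.

Step 20
Reactants: 25 enal
Product: 26 dialdehyde (C7HO on C1 plus the enal)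
Conditions: (COCl)2, DMSO, CH2Cl2, −78 to −40 °C; Et3N, to 0 °C
Reagents that add atoms: none
Why: Under Swern conditions a primary triethylsilyl ether is cleaved by the activated sulfoxide and oxidised directly to the aldehyde, while the tertiary triethylsilyl, tert-butyldimethylsilyl and tert-butyldiphenylsilyl ethers persist.

Step 21
Reactants: 26 dialdehyde
Product: 27 (E)-alkenyl pinacol boronate at C15 (C14=C15 E)
Conditions: vinylboronic acid pinacol ester (3 equiv), second-generation Hoveyda–Grubbs catalyst (5 mol %), CH2Cl2, 40 °C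
Reagents that add atoms: vinylboronic acid pinacol ester, C=CB1OC(C)(C)C(C)(C)O1
Why: Olefin cross-metathesis engages only the monosubstituted C14=C15 alkene, the tri- and tetrasubstituted alkenes and the aldehydes being spectators, and the bulky boronate favours the E-alkene.

Step 22
Reactants: 28 6-methylhept-5-en-2-one
Product: 30 6-methylhepta-1,5-dien-2-yl triflate, via kinetic lithium enolate 29 (not isolated)
Conditions: LiN(i-Pr)2, THF, −78 °C; PhNTf2, −78 to 0 °C
Reagents that add atoms: N-phenylbis(trifluoromethanesulfonimide), O=S(=O)(N(c1ccccc1)S(=O)(=O)C(F)(F)F)C(F)(F)F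
Why: Kinetic deprotonation of the methyl ketone at CH3 followed by O-triflation gives the 1,1-disubstituted enol triflate that carries C16, its methylene and the homoprenyl tail.

Step 23
Reactants: 27 alkenyl boronate; 30 enol triflate
Product: 31 ene precursor, a dialdehyde with the chain C8H=C11(C12H2OSiMe2t-Bu)–C13H2–C14H=C15H–C16(=CH2)–homoprenyl (C14=C15 E)
Conditions: Pd(PPh3)4 (5 mol %), K3PO4, THF/H2O, rt to 40 °C
Reagents that add atoms: none
Why: The sp2–sp2 Suzuki–Miyaura coupling forms C15–C16 with retention of the E-boronate geometry and tolerates the non-enolisable aldehyde, the enal and the silyl ethers.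

Step 24
Reactants: 31 ene precursor
Product: 32 spiro alcohol, ring B closed, 7-OH and the C8 side chain cis and both on the C2 side of ring B, C11=C13 with C14 cis to C12 (Z)
Conditions: Me2AlCl (3 equiv), CH2Cl2, −78 to −40 °C
Reagents that add atoms: none
Why: In this Lewis-acid-promoted intramolecular carbonyl-ene reaction (type 1, five-membered ring) C8 attacks the C7 aldehyde while a doubly allylic hydrogen of C13 moves to oxygen; the cyclic transition state forces OH and side chain cis and puts C14 anti to C8, and the bulky non-chelating C6-OSiEt3 group, with its opposed C–O dipole, should keep the complexed carbonyl oxygen and the alkene on the C2 side.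

Step 25
Reactants: 32 spiro alcohol
Product: 33 diol (C12H2OH and 7-OH free; C3'-OSiPh2t-Bu and C6-OSiEt3 kept)
Conditions: HF·pyridine, pyridine, THF, 0 °C
Reagents that add atoms: none
Why: Buffered fluoride desilylation under steric control removes the unhindered primary allylic tert-butyldimethylsilyl ether first, and a premature loss of the hindered tertiary silyl ether would be harmless for the next step.

Step 26
Reactants: 33 diol
Product: 34 C12 acetate of 33
Conditions: Ac2O (1.2 equiv), pyridine, CH2Cl2, 0 °C
Reagents that add atoms: acetic anhydride, CC(=O)OC(C)=O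
Why: Acylation without a nucleophilic catalyst is selective for the unhindered primary allylic alcohol over the secondary C7 alcohol, which is flanked by the spiro carbon.

Step 27
Reactants: 34 acetate
Product: 35 target CNP0204268.1
Conditions: HF·pyridine (excess), pyridine, THF, 0 °C to rt
Reagents that add atoms: none
Why: Global fluoride desilylation in a buffered, weakly acidic medium frees the C3' and C6 hydroxyl groups without acetate migration or damage to the enal and the triene.

Compound list
1 | methyl 2,5-dihydroxybenzoate | COC(=O)c1cc(O)ccc1O | starting material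
2 | 2-methoxycarbonyl-1,4-benzoquinone | COC(=O)C1=CC(=O)C=CC1=O | intermediate
3 | (E)-1-acetoxybuta-1,3-diene | C=C/C=C/OC(C)=O | starting material
4 | cis-fused endo adduct with angular ester | COC(=O)[C@]12C(=O)C=CC(=O)[C@H]1CC=C[C@H]2OC(C)=O | intermediate
5 | saturated cis-fused 3,6-dione | COC(=O)[C@]12C(=O)CCC(=O)[C@H]1CCC[C@H]2OC(C)=O | intermediate
6 | C3 ethylene ketal | COC(=O)[C@]12C(=O)CCC3(OCCO3)[C@H]1CCC[C@H]2OC(C)=O | intermediate
7 | C6 tertiary alcohol | COC(=O)[C@]12[C@@](C)(O)CCC3(OCCO3)[C@H]1CCC[C@H]2OC(C)=O | intermediate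
8 | C6 triethylsilyl ether | COC(=O)[C@]12[C@@](C)(O[Si](CC)(CC)CC)CCC3(OCCO3)[C@H]1CCC[C@H]2OC(C)=O | intermediate
9 | C10/C7 diol | OC[C@]12[C@@](C)(O[Si](CC)(CC)CC)CCC3(OCCO3)[C@H]1CCC[C@H]2O | intermediate
10 | keto aldehyde | O=C[C@]12[C@@](C)(O[Si](CC)(CC)CC)CCC3(OCCO3)[C@H]1CCCC2=O | intermediate
11 | vinyl ketone | C=C[C@]12[C@@](C)(O[Si](CC)(CC)CC)CCC3(OCCO3)[C@H]1CCCC2=O | intermediate
12 | C7=C3' silyl enol ether | C=C[C@]12[C@@](C)(O[Si](CC)(CC)CC)CCC3(OCCO3)[C@H]1CCC=C2O[Si](C)(C)C(C)(C)C | intermediate
13 | aldehyde silyl ester (not isolated) | C=C[C@]1([C@H](CCC=O)C2(OCCO2)CC[C@]1(C)O[Si](CC)(CC)CC)C(=O)O[Si](C)(C)C(C)(C)C | intermediate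
14 | monocyclic diol | C=C[C@]1([C@H](CCCO)C2(OCCO2)CC[C@]1(C)O[Si](CC)(CC)CC)CO | intermediate
15 | C3' tert-butyldiphenylsilyl ether | C=C[C@]1([C@H](CCCO[Si](c2ccccc2)(c2ccccc2)C(C)(C)C)C2(OCCO2)CC[C@]1(C)O[Si](CC)(CC)CC)CO | intermediate
16 | prop-2-yn-1-ol | C#CCO | starting material
17 | alkenylmagnesium alkoxide (not isolated) | Br[Mg]/C=C(/CC=C)CO[Mg]Br | intermediate
18 | (Z)-2-(iodomethylene)pent-4-en-1-ol | I/C=C(/CC=C)CO | intermediate
19 | silyl ether of 18 | I/C=C(/CC=C)CO[Si](C)(C)C(C)(C)C | intermediate
20 | B-alkyl borane, C7 oxygen as borinate (not isolated) | C12CCCC(CCC1)B2CC[C@]3([C@H](CCCO[Si](c4ccccc4)(c4ccccc4)C(C)(C)C)C4(OCCO4)CC[C@]3(C)O[Si](CC)(CC)CC)COB5C6CCCC5CCC6 | intermediate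
21 | coupled ketal alcohol | C=CC/C(CO[Si](C)(C)C(C)(C)C)=C/CC[C@]1([C@H](CCCO[Si](c2ccccc2)(c2ccccc2)C(C)(C)C)C2(OCCO2)CC[C@]1(C)O[Si](CC)(CC)CC)CO | intermediate
22 | C3 keto alcohol | C=CC/C(CO[Si](C)(C)C(C)(C)C)=C/CC[C@]1([C@H](CCCO[Si](c2ccccc2)(c2ccccc2)C(C)(C)C)C(=O)CC[C@]1(C)O[Si](CC)(CC)CC)CO | intermediate
23 | C7 triethylsilyl ether ketone | C=CC/C(CO[Si](C)(C)C(C)(C)C)=C/CC[C@]1([C@H](CCCO[Si](c2ccccc2)(c2ccccc2)C(C)(C)C)C(=O)CC[C@]1(C)O[Si](CC)(CC)CC)CO[Si](CC)(CC)CC | intermediate
24 | tertiary allylic alcohol | C=CC/C(CO[Si](C)(C)C(C)(C)C)=C/CC[C@]1([C@H](CCCO[Si](c2ccccc2)(c2ccccc2)C(C)(C)C)[C@@](O)(C(C)=C)CC[C@]1(C)O[Si](CC)(CC)CC)CO[Si](CC)(CC)CC | intermediate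
25 | (E)-enal | C=CC/C(CO[Si](C)(C)C(C)(C)C)=C/CC[C@]1([C@H](CCCO[Si](c2ccccc2)(c2ccccc2)C(C)(C)C)/C(=C(\C)C=O)CC[C@]1(C)O[Si](CC)(CC)CC)CO[Si](CC)(CC)CC | intermediate
26 | dialdehyde | C=CC/C(CO[Si](C)(C)C(C)(C)C)=C/CC[C@]1([C@H](CCCO[Si](c2ccccc2)(c2ccccc2)C(C)(C)C)/C(=C(\C)C=O)CC[C@]1(C)O[Si](CC)(CC)CC)C=O | intermediate
27 | (E)-alkenyl pinacol boronate | CC1(C)OB(OC1(C)C)/C=C/C/C(CO[Si](C)(C)C(C)(C)C)=C/CC[C@]2([C@H](CCCO[Si](c3ccccc3)(c3ccccc3)C(C)(C)C)/C(=C(\C)C=O)CC[C@]2(C)O[Si](CC)(CC)CC)C=O | intermediate
28 | 6-methylhept-5-en-2-one | CC(=O)CCC=C(C)C | starting material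
29 | kinetic lithium enolate (not isolated) | [Li]OC(=C)CCC=C(C)C | intermediate
30 | 6-methylhepta-1,5-dien-2-yl triflate | C=C(CCC=C(C)C)OS(=O)(=O)C(F)(F)F | intermediate
31 | ene precursor | CC(C)=CCCC(=C)/C=C/C/C(CO[Si](C)(C)C(C)(C)C)=C/CC[C@]1([C@H](CCCO[Si](c2ccccc2)(c2ccccc2)C(C)(C)C)/C(=C(\C)C=O)CC[C@]1(C)O[Si](CC)(CC)CC)C=O | intermediate
32 | spiro alcohol | C=C(/C=C/C=C(\CO[Si](C)(C)C(C)(C)C)[C@@H]1CC[C@]2([C@H](CCCO[Si](c3ccccc3)(c3ccccc3)C(C)(C)C)/C(=C(\C)C=O)CC[C@]2(C)O[Si](CC)(CC)CC)[C@@H]1O)CCC=C(C)C | intermediate
33 | C12/C7 diol | C=C(/C=C/C=C(\CO)[C@@H]1CC[C@]2([C@H](CCCO[Si](c3ccccc3)(c3ccccc3)C(C)(C)C)/C(=C(\C)C=O)CC[C@]2(C)O[Si](CC)(CC)CC)[C@@H]1O)CCC=C(C)C | intermediate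
34 | C12 acetate | C=C(/C=C/C=C(\COC(C)=O)[C@@H]1CC[C@]2([C@H](CCCO[Si](c3ccccc3)(c3ccccc3)C(C)(C)C)/C(=C(\C)C=O)CC[C@]2(C)O[Si](CC)(CC)CC)[C@@H]1O)CCC=C(C)C | intermediate
35 | CNP0204268.1 | C=C(/C=C/C=C(\COC(C)=O)[C@@H]1CC[C@]2([C@H](CCCO)/C(=C(\C)C=O)CC[C@]2(C)O)[C@@H]1O)CCC=C(C)C | target

Total step count: 27. Longest linear sequence: 24 steps (steps 1–12, 15–21, 23–27).

Steps most likely to fail

1. Step 2 (key step).
   - What may go wrong: the catalyst may cover one quinone face incompletely with this small dienyl ester. The Lewis acid may also induce enolisation of the adduct, followed by loss of acetic acid.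
   - Fallback: setting out from 2 and 3, the cycloaddition is run without catalyst (toluene, rt). This should give the same endo adduct as a racemate, that is 4 together with the antipodal adduct F1. Hydrogenation as in step 3 then gives 5 together with the antipodal saturated dione F2. Preparative chromatography on a chiral stationary phase separates the two, and the route is rejoined at 5.

2. Step 24.
   - What may go wrong: the Lewis acid may cause side reactions along the skipped polyene, such as proton loss from C12 instead of C13 or cationic cyclisation. The preference for the C2 side of ring B may also be eroded.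
   - Fallback: setting out from 26, ring B is closed before the polyene exists. Me2AlCl in CH2Cl2 at −78 °C acts on the simple allyl-substituted dialdehyde and should give the spiro alcohol with a terminal diene F3. Cross-metathesis of its terminal alkene with vinylboronic acid pinacol ester gives the dienyl pinacol boronate F4. Suzuki–Miyaura coupling with 30 returns to the route at 32.

3. Step 19.
   - What may go wrong: control of the tetrasubstituted alkene geometry in the chromate shift may be poor. The tertiary allylic alcohol may dehydrate under the acidic conditions. The C7 silyl ether may be lost before the shift is complete.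
   - Fallback: setting out from 24, a non-oxidative and reversible 1,3-transposition with Ph3SiOReO3 (catalytic, Et2O, −50 to 0 °C) gives the primary allylic alcohol F5. Its geometry is then set by product stability, and the unwanted isomer can be resubjected. Oxidation with MnO2 in CH2Cl2 returns to the route at 25.

Further compounds
F1 | step 2 | antipodal adduct (enantiomer of 4) | COC(=O)[C@@]12C(=O)C=CC(=O)[C@@H]1CC=C[C@@H]2OC(C)=O
F2 | step 2 | antipodal saturated dione (enantiomer of 5) | COC(=O)[C@@]12C(=O)CCC(=O)[C@@H]1CCC[C@@H]2OC(C)=O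
F3 | step 24 | spiro alcohol with a terminal diene | C=C/C=C(\CO[Si](C)(C)C(C)(C)C)[C@@H]1CC[C@]2([C@H](CCCO[Si](c3ccccc3)(c3ccccc3)C(C)(C)C)/C(=C(\C)C=O)CC[C@]2(C)O[Si](CC)(CC)CC)[C@@H]1O
F4 | step 24 | dienyl pinacol boronate | CC1(C)OB(OC1(C)C)/C=C/C=C(\CO[Si](C)(C)C(C)(C)C)[C@@H]2CC[C@]3([C@H](CCCO[Si](c4ccccc4)(c4ccccc4)C(C)(C)C)/C(=C(\C)C=O)CC[C@]3(C)O[Si](CC)(CC)CC)[C@@H]2O
F5 | step 19 | primary allylic alcohol | C=CC/C(CO[Si](C)(C)C(C)(C)C)=C/CC[C@]1([C@H](CCCO[Si](c2ccccc2)(c2ccccc2)C(C)(C)C)/C(=C(\C)CO)CC[C@]1(C)O[Si](CC)(CC)CC)CO[Si](CC)(CC)CC
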